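## The problem

Target 15 is a trans-2,3-disubstituted 2,3-dihydro-1-benzofuran. C2 carries a 1-formylvinyl group, C3 a 3-methylbutanoate, and C5 a (1R)-1-acyloxyethyl chain whose acid is (2R)-2-methylbutanoic acid. Two of the four stereocentres are easy: the acid α-carbon can be bought, and the side-chain carbinol can be set on a simple aryl methyl ketone. That carbinol lies across the benzene ring from C2 and C3 and cannot influence them. C2 and C3 are adjacent and can control each other, so the real task is to create this pair trans and in the (2R,3S) sense under an external chiral influence. Because the side chain is already homochiral, an error there shows up as a diastereomer, not an enantiomer.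

The molecule tolerates little. The enal is a Michael acceptor. The C3 ester is benzylic and can be eliminated towards the aromatic benzofuran. The C5 ester is benzylic and para to the ring oxygen, so it ionises under acid and would be expelled as a quinone methide if that oxygen were ever a free phenoxide. Every carbonyl group on the C2 chain sits β to the aryloxy oxygen, which invites ring opening by retro-oxa-Michael elimination whenever an α-hydrogen is acidic.

A short route is possible because of the polarity pattern of the dihydrofuran ring. C3 is a benzylic carbinol carbon ortho to O1, a latent aryl aldehyde. C2 is the β-carbon of a three-carbon acrylic unit hanging from O1. Both are electrophilic in the obvious precursor, and they can be joined if the aldehyde is turned into a nucleophilic ketyl.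

## Retrosynthesis

**15 to 13.** The exocyclic C=CH2 bond of the acrolein unit is cut first, which leads back to aldehyde 13 and a one-carbon iminium electrophile (through Mannich base 14). The enal is the most reactive function and should appear last. Once the α-carbon is sp2 the chain has no α-hydrogen, so the ring can no longer open. The forward reaction must trap the enol of 13 faster than that enol expels the ring oxygen.

**13 to 11 to 10.** Two functional-group changes follow, with no skeletal bond cut. The aldehyde is taken back to the dimethylamide 11 (through hemiaminal 12), and the C3 ester to the free alcohol 10. The amide holds the aldehyde oxidation level in a form that survives divalent samarium and acylation, and that can be told apart from the two esters at the reduction stage. Acylating before reducing keeps a free hydroxyl away from the zirconium hydride and from the aldehyde.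

**10 to 9.** The C2–C3 bond is cut, which opens the ring and removes both ring stereocentres at once. The neighbouring cut at O1–C2 would need C3 to be made first by an asymmetric carbonyl addition, followed by a separate diastereoselective C–O closure. The C2–C3 cut instead leads to an acyclic aryl aldehyde with an (E)-aryloxyacrylamide on the ortho oxygen (9), which needs only one bond to be formed from a phenol and an alkyne. The forward reaction must join two electrophilic carbons, place the C3 oxygen trans to the C2 chain, and choose one face. The first two follow from ketyl–olefin reactivity. The third is asked of a chiral aminodiol ligand on samarium. To give the ligand a fair chance, the acceptor is an amide, whose strongly Lewis-basic carbonyl can bind the same samarium centre as the ketyl oxygen. The cost of failure is limited because the wrong isomer is a diastereomer of 10 and can be removed by a resolution that doubles as the next acylation.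

**9 to 6 and 7.** The side-chain ester C–O bond is cut here and not earlier. In 6 the ring oxygen is already a vinylogous carbamate oxygen, and its lone pair is drawn into the acrylamide. If the ester were present while this oxygen was still a phenoxide (during formylation or aryl ether formation), a 1,6-elimination of carboxylate to a quinone methide would be expected. The forward step is a Steglich esterification through O-acylisourea 8, which does not touch the carbinol C–O bond.

**6 to 4 and 5.** The O–C(vinyl) bond is cut, giving salicylaldehyde 4 and N,N-dimethylprop-2-ynamide 5. An amine-catalysed oxa-Michael addition makes this bond with (E) geometry. The acidic salicylaldehyde phenol reacts, and the secondary alcohol does not.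

**4 to 2 to 1.** The formyl C–C bond ortho to the phenol is cut, giving 2 (through salicyl alcohol 3). The carbinol C–H bond is then cut, giving 4'-hydroxyacetophenone 1. Formylation is directed by the phenol to the only open ortho positions, which are equivalent. The carbinol centre comes from asymmetric transfer hydrogenation of the ketone. No protecting group is needed if the carbinol survives the formylation.

## Roads not taken

**Alternative 1:** This road cuts both C2–C3 and O1–C2. Salicylaldehyde A1, which already carries the side-chain ester, would be annulated with a chiral methallylsulfonium ylide (Cs2CO3) to give the isopropenyl carbinol A2. The ylide carbon adds to the aldehyde, and the phenoxide oxygen then displaces the sulfide from the same carbon.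

- **Merits.** The ring, both stereocentres and all three carbons of the future acrolein arrive in one step. The endgame is only acylation and allylic oxidation of the isopropenyl group with SeO2. It never passes through an enolisable β-aryloxy aldehyde, and in that respect it is better than the chosen plan.
- **Weak points.** The betaine from a sulfonium ylide and an aldehyde normally closes through its own alkoxide to an epoxide, so the phenoxide closure has to win a competition it usually loses. Allylic sulfonium ylides also undergo sigmatropic shifts and can react at the γ-carbon. A1 has to be used as a free phenoxide, which is the arrangement that expels the para benzylic carboxylate. A stoichiometric chiral sulfide is needed. SeO2 must then discriminate on a molecule with two benzylic esters.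
- **Comparison.** Absolute control rests on an unproven reagent here as well, so the two plans are equal on that count. The chosen plan offers an order of events in which the ring oxygen is never a phenoxide next to the benzylic ester, and a ring closure whose trans preference has close analogy.

**Alternative 2:** This road cuts O1–C2 and the bond between the α-carbon and the carbonyl carbon. The allenyl phenol A3 (from A1 by asymmetric allenylation and silylation) would be treated with PdCl2, CuCl2, CO and N,O-dimethylhydroxylamine. The phenol oxygen adds to the allene carbon next to C3 in a 5-exo closure. The vinyl complex of divalent palladium at the central carbon inserts CO, and the acyl group is trapped by the amine to give acrylamide A4.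

- **Merits.** The methylene group is present from the start, so no late α-methylenation is needed. C2 is set by the existing C3 centre, which in turn comes from a conventional asymmetric carbonyl addition. This stereochemical logic is more conservative than a ligand-controlled ketyl cyclisation, and the endgame is safer against ring opening.
- **Weak points.** The phenol of A3 is again free beside the para benzylic ester. The trans preference of oxypalladation next to a silyloxy group is not assured. An amine nucleophile under oxidative Pd/Cu/CO conditions can bind the metal or be carbonylated itself. After A4 there remain desilylation, acylation, and reduction of an N-methoxy-N-methyl acrylamide to an enal in the presence of two esters, where 1,4-reduction competes.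
- **Comparison.** The chosen plan is shorter, uses no protecting group, and sets both ring centres in one step. It pays for this with the unproven face selection.

**Alternative 3:** This road cuts O1–C2 of the dihydrofuran in A8 and traces it to a chroman. Chromene A5 would be converted by Jacobsen epoxidation into epoxide A6. The epoxide would be opened at C4 by 3-methylbutanoic acid to the trans chromanol A7. Tf2O and 2,6-di-tert-butylpyridine would turn the C3 hydroxyl into a triflate, which the ring oxygen displaces from the rear. The six-membered ring contracts, and the tertiary cation loses a proton to give the isopropenyl ester A8.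

- **Merits.** Absolute configuration comes from an epoxidation for which 2,2-dimethylchromenes are the best substrates. This is clearly more dependable than the ligand control in the chosen plan. The trans relationship follows from two stereospecific inversions. The isopropenyl group appears in the same step, leaving only the SeO2 oxidation.
- **Weak points.** The neighbouring C4 ester can take part in the ionisation through an acyloxonium ion in place of the ring oxygen. The cation has more than one way to lose a proton. Triflation is run on a molecule with two ionisable benzylic esters. The sequence is at least as long once the chromene has been built and the side chain reduced and esterified.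
- **Comparison.** The chosen plan is shorter, milder (no triflate, no SeO2), and has a resolution-based fallback for the step where this alternative is stronger.

Key step: step 5

## Route

Assumption: the face selected by the samarium–aminodiol complex on this substrate cannot be predicted, so step 5 is written for the ligand enantiomer that gives 10.

Step 1
Reactants: 1 4'-hydroxyacetophenone
Product: 2 4-[(1R)-1-hydroxyethyl]phenol
Conditions: RuCl[(R,R)-TsDPEN](p-cymene) (1 mol %), HCO2H/Et3N (5:2), EtOAc, 30 °C
Reagents that add atoms: none
Why: Noyori asymmetric transfer hydrogenation of an aryl methyl ketone; the (R,R)-diamine complex of divalent ruthenium delivers hydride to the Si face of aryl methyl ketones and gives (R)-1-arylethanols, and the formic acid medium keeps the phenol protonated so the ketone is not deactivated as a phenoxide.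

Step 2
Reactants: 2 4-[(1R)-1-hydroxyethyl]phenol
Product: 4 2-hydroxy-5-[(1R)-1-hydroxyethyl]benzaldehyde, via salicyl alcohol 3 (not isolated)
Conditions: MgCl2, Et3N, (CH2O)n, THF, reflux; then cold aq. NH4Cl
Reagents that add atoms: paraformaldehyde (source of formaldehyde), C=O
Why: Magnesium-mediated ortho-formylation of a phenol (Casnati–Skattebøl reaction): the magnesium phenoxide delivers formaldehyde to the ortho carbon and the resulting salicyl alkoxide 3 is oxidised within the chelate by a second formaldehyde through hydride transfer; the para position is blocked, the two ortho positions are equivalent, and the carbinol centre takes no part.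

Step 3
Reactants: 4 2-hydroxy-5-[(1R)-1-hydroxyethyl]benzaldehyde; 5 N,N-dimethylprop-2-ynamide
Product: 6 (2E)-3-{2-formyl-4-[(1R)-1-hydroxyethyl]phenoxy}-N,N-dimethylprop-2-enamide
Conditions: 1,4-diazabicyclo[2.2.2]octane (DABCO, 20 mol %), MeCN, 0 °C → rt
Reagents that add atoms: none
Why: Amine-catalysed oxa-Michael addition of a phenol to an activated alkyne: DABCO adds to the propiolamide, the acidic salicylaldehyde phenol protonates the zwitterion, and its phenoxide then adds and expels the amine to leave the thermodynamically preferred (E)-aryloxyacrylamide; the much less acidic secondary alcohol does not compete, and gentle warming may be needed because a propiolamide is less electrophilic than a propiolate.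

Step 4
Reactants: 6 (2E)-3-{2-formyl-4-[(1R)-1-hydroxyethyl]phenoxy}-N,N-dimethylprop-2-enamide; 7 (2R)-2-methylbutanoic acid
Product: 9 (1R)-1-(4-{[(1E)-3-(dimethylamino)-3-oxoprop-1-en-1-yl]oxy}-3-formylphenyl)ethyl (2R)-2-methylbutanoate, via O-acylisourea 8 (not isolated)
Conditions: DCC, 4-(dimethylamino)pyridine (DMAP, 10 mol %), CH2Cl2, 0 °C → rt
Reagents that add atoms: none
Why: Steglich esterification through O-acylisourea 8 and the acylpyridinium ion: the carbinol C–O bond is not broken, so the (1R) centre is retained, and the α-centre of the acid is not enolised under these mild conditions; the ring oxygen is by now a vinylogous carbamate oxygen and can no longer push out the new carboxylate as a quinone methide.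

Step 5
Reactants: 9 (1R)-1-(4-{[(1E)-3-(dimethylamino)-3-oxoprop-1-en-1-yl]oxy}-3-formylphenyl)ethyl (2R)-2-methylbutanoate
Product: 10 (1R)-1-{(2R,3S)-2-[2-(dimethylamino)-2-oxoethyl]-3-hydroxy-2,3-dihydro-1-benzofuran-5-yl}ethyl (2R)-2-methylbutanoate
Conditions: SmI2 (2.5 equiv), C2-symmetric 2,2'-(benzylazanediyl)bis(1-phenylethan-1-ol) (2.5 equiv, used as whichever enantiomer delivers the 2R,3S ring), MeOH (10 equiv), THF, −78 °C, 9 added slowly
Reagents that add atoms: none
Why: Proposed new method: divalent samarium reduces the aryl aldehyde of 9 to a samarium-bound ketyl, a nucleophilic radical at the future C3, which adds to the electron-poor β-carbon of the (E)-aryloxyacrylamide (the future C2); the α-carbamoyl radical is reduced by a second equivalent to a samarium enolate that MeOH protonates before it can expel the ring oxygen. The closest known reaction types are the SmI2-promoted cyclisation of aldehydes onto β-alkoxyacrylates, which gives 2,3-trans cyclic ethers, and ligand-controlled enantioselective samarium ketyl–olefin cyclisations with a chiral aminodiol; neither has been shown for an aryl aldehyde adding to an aryloxyacrylamide under ligand control. The dihydrofuran ring closes in the 5-exo-trig mode. The trans relationship of C2 and C3 follows from a transition state in which the bulky O–Sm group and the acrylamide chain lie anti on the forming ring. The absolute configuration of both centres has to come from the aminodiol on samarium, helped by two-point binding of the metal to the ketyl oxygen and the amide carbonyl, because the carbinol centre across the arene is too remote to matter. The step needs chemoselectivity for the aldehyde: the acrylamide is not reduced by SmI2 without strong donor additives, and the benzylic ester sits meta to the ketyl carbon, so the radical anion cannot expel it. Slow addition keeps the ketyl concentration low and disfavours pinacol coupling.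

Step 6
Reactants: 10 (1R)-1-{(2R,3S)-2-[2-(dimethylamino)-2-oxoethyl]-3-hydroxy-2,3-dihydro-1-benzofuran-5-yl}ethyl (2R)-2-methylbutanoate
Product: 11 (1R)-1-{(2R,3S)-2-[2-(dimethylamino)-2-oxoethyl]-3-(3-methylbutanoyloxy)-2,3-dihydro-1-benzofuran-5-yl}ethyl (2R)-2-methylbutanoate
Conditions: 3-methylbutanoyl chloride, pyridine, DMAP (5 mol %), CH2Cl2, 0 °C
Reagents that add atoms: 3-methylbutanoyl chloride, CC(C)CC(=O)Cl
Why: DMAP-catalysed acylation of a secondary benzylic alcohol with an acid chloride; the C3–O bond is untouched, so the (3S) centre is kept, and pyridine is too weak a base to deprotonate α to the amide and open the ring.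

Step 7
Reactants: 11 (1R)-1-{(2R,3S)-2-[2-(dimethylamino)-2-oxoethyl]-3-(3-methylbutanoyloxy)-2,3-dihydro-1-benzofuran-5-yl}ethyl (2R)-2-methylbutanoate
Product: 13 (1R)-1-[(2R,3S)-3-(3-methylbutanoyloxy)-2-(2-oxoethyl)-2,3-dihydro-1-benzofuran-5-yl]ethyl (2R)-2-methylbutanoate, via zirconium hemiaminal 12 (not isolated)
Conditions: Cp2Zr(H)Cl (1.5 equiv), THF, rt, 20 min; then H2O/silica gel, 0 °C; used crude
Reagents that add atoms: water, O (12 is hydrolysed on work-up; if it collapses through the iminium ion the aldehyde oxygen comes from water)
Why: Chemoselective partial reduction of a tertiary amide with Cp2Zr(H)Cl: hydrozirconation of the amide carbonyl gives the zirconium N,O-hemiaminal 12, which is not reduced further and releases aldehyde 13 only on hydrolysis; carboxylic esters are known to survive this reagent, and no stereocentre is touched.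

Step 8
Reactants: 13 (1R)-1-[(2R,3S)-3-(3-methylbutanoyloxy)-2-(2-oxoethyl)-2,3-dihydro-1-benzofuran-5-yl]ethyl (2R)-2-methylbutanoate
Product: 15 (1R)-1-[(2R,3S)-3-(3-methylbutanoyloxy)-2-(3-oxoprop-1-en-2-yl)-2,3-dihydro-1-benzofuran-5-yl]ethyl (2R)-2-methylbutanoate, via Mannich base 14 (not isolated)
Conditions: dimethylmethyleneiminium iodide (2.5 equiv), Et3N, CH2Cl2, 0 °C → rt
Reagents that add atoms: dimethylmethyleneiminium iodide, C=[N+](C)C.[I-]
Why: α-Methylenation of an aldehyde by Mannich reaction with dimethylmethyleneiminium iodide, followed by elimination of dimethylamine from Mannich base 14 under Et3N; the iminium ion traps the enol as it forms, excess salt scavenges the liberated amine, and once the α-carbon is sp2 no α-hydrogen is left to trigger loss of the ring oxygen, while C2 itself is not deprotonated.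

## Compound list

1 | 4'-hydroxyacetophenone | CC(=O)c1ccc(O)cc1 | starting material
2 | 4-[(1R)-1-hydroxyethyl]phenol | C[C@@H](O)c1ccc(O)cc1 | intermediate
3 | 4-[(1R)-1-hydroxyethyl]-2-(hydroxymethyl)phenol (present as its magnesium salt) | C[C@@H](O)c1ccc(O)c(CO)c1 | intermediate (not isolated)
4 | 2-hydroxy-5-[(1R)-1-hydroxyethyl]benzaldehyde | C[C@@H](O)c1ccc(O)c(C=O)c1 | intermediate
5 | N,N-dimethylprop-2-ynamide (N,N-dimethylpropiolamide) | C#CC(=O)N(C)C | starting material
6 | (2E)-3-{2-formyl-4-[(1R)-1-hydroxyethyl]phenoxy}-N,N-dimethylprop-2-enamide | C[C@@H](O)c1ccc(O/C=C/C(=O)N(C)C)c(C=O)c1 | intermediate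
7 | (2R)-2-methylbutanoic acid | CC[C@@H](C)C(=O)O | starting material
8 | N,N'-dicyclohexyl-O-[(2R)-2-methylbutanoyl]isourea | CC[C@@H](C)C(=O)OC(=NC1CCCCC1)NC1CCCCC1 | intermediate (not isolated)
9 | (1R)-1-(4-{[(1E)-3-(dimethylamino)-3-oxoprop-1-en-1-yl]oxy}-3-formylphenyl)ethyl (2R)-2-methylbutanoate | O=Cc1cc([C@@H](C)OC(=O)[C@H](C)CC)ccc1O/C=C/C(=O)N(C)C | intermediate
10 | (1R)-1-{(2R,3S)-2-[2-(dimethylamino)-2-oxoethyl]-3-hydroxy-2,3-dihydro-1-benzofuran-5-yl}ethyl (2R)-2-methylbutanoate | CN(C)C(=O)C[C@H]1Oc2ccc([C@@H](C)OC(=O)[C@H](C)CC)cc2[C@@H]1O | intermediate
11 | (1R)-1-{(2R,3S)-2-[2-(dimethylamino)-2-oxoethyl]-3-(3-methylbutanoyloxy)-2,3-dihydro-1-benzofuran-5-yl}ethyl (2R)-2-methylbutanoate | CN(C)C(=O)C[C@H]1Oc2ccc([C@@H](C)OC(=O)[C@H](C)CC)cc2[C@@H]1OC(=O)CC(C)C | intermediate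
12 | chlorobis(cyclopentadienyl)zirconium N,O-hemiaminal of 11 (zirconium bound to the former amide oxygen, H on the former carbonyl carbon; both epimers at that carbon) | CN(C)C(O[Zr](Cl)(C1C=CC=C1)C1C=CC=C1)C[C@H]1Oc2ccc([C@@H](C)OC(=O)[C@H](C)CC)cc2[C@@H]1OC(=O)CC(C)C | intermediate (not isolated)
13 | (1R)-1-[(2R,3S)-3-(3-methylbutanoyloxy)-2-(2-oxoethyl)-2,3-dihydro-1-benzofuran-5-yl]ethyl (2R)-2-methylbutanoate | O=CC[C@H]1Oc2ccc([C@@H](C)OC(=O)[C@H](C)CC)cc2[C@@H]1OC(=O)CC(C)C | intermediate
14 | (1R)-1-{(2R,3S)-2-[1-(dimethylamino)-3-oxopropan-2-yl]-3-(3-methylbutanoyloxy)-2,3-dihydro-1-benzofuran-5-yl}ethyl (2R)-2-methylbutanoate (both epimers at the new carbon) | CN(C)CC(C=O)[C@H]1Oc2ccc([C@@H](C)OC(=O)[C@H](C)CC)cc2[C@@H]1OC(=O)CC(C)C | intermediate (not isolated)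
15 | (1R)-1-[(2R,3S)-3-(3-methylbutanoyloxy)-2-(3-oxoprop-1-en-2-yl)-2,3-dihydro-1-benzofuran-5-yl]ethyl (2R)-2-methylbutanoate | C=C(C=O)[C@H]1Oc2ccc([C@@H](C)OC(=O)[C@H](C)CC)cc2[C@@H]1OC(=O)CC(C)C | target

## Step count and risks

Total: 8 steps. Longest linear sequence: 8 steps (1 to 15); 5 and 7 are purchased.

**Step 5 (key step, proposed new method).**
- **What may go wrong.** The most likely failure is poor facial selectivity: the aminodiol–samarium complex may not distinguish the two faces, because the substrate offers only the ketyl oxygen and the amide carbonyl as binding points, and both trans isomers would then form. Pinacol dimerisation of the stabilised aryl ketyl, simple reduction of the aldehyde, and ring-opening elimination from the samarium enolate are the other ways to lose material.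
- **Fallback (known chemistry), from 9 back to 11.** The cyclisation is run with SmI2 and MeOH alone, the established ketyl–olefin cyclisation of an aldehyde onto a β-oxyacrylic acceptor, which needs only the trans preference. It should give 10 mixed with its diastereomer, the (2S,3R) hydroxy amide F1. The mixture is then treated with vinyl 3-methylbutanoate and immobilised Candida antarctica lipase B in tert-butyl methyl ether. This is a lipase kinetic resolution of a cyclic benzylic secondary alcohol. By the empirical size rule for such acylations (aryl as the large group), the (3S) carbinol of 10 is the one that fits the enzyme. 10 should therefore be acylated directly to 11, while F1 stays as the alcohol and is removed by chromatography. This replaces step 6 and costs the material that cyclised on the wrong face.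

**Step 8.**
- **What may go wrong.** Ring opening by loss of the aryloxy oxygen from the enol or enolate of 13 (retro-oxa-Michael elimination), promoted by Et3N or by liberated dimethylamine before the Mannich reaction occurs.
- **Fallback, from crude 13 back to 15.** The aldehyde is converted with Et3SiOTf and Et3N at −78 °C into the triethylsilyl enol ether F2, in which no enolate is present. F2 is treated with dimethylmethyleneiminium iodide in CH2Cl2 (silyl enol ether Mannich reaction) to give 14, this time isolated. 14 is quaternised with MeI to the trimethylammonium iodide F3, and F3 loses trimethylamine on stirring with aqueous NaHCO3 to give 15.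

**Step 7.**
- **What may go wrong.** Decomposition of 13 during hydrolysis of 12 and on silica (the same elimination as above, through the iminium–enamine manifold), or slow attack of excess hydride on the activated C3 ester.
- **Fallback, from 11 back to 13.** After the Cp2Zr(H)Cl reduction and a cold aqueous quench, the crude aldehyde is reduced at once with NaBH4 in MeOH at −20 °C to the primary alcohol F4. F4 is stable and can be purified and stored. It is oxidised with Dess–Martin periodinane and NaHCO3 in CH2Cl2 immediately before step 8, which delivers 13 under neutral conditions without chromatography.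

**Step 2.**
- **What may go wrong.** Erosion of the carbinol configuration through reversible quinone methide formation from the magnesium phenoxide at reflux, and hydride-transfer oxidation of the secondary carbinol by formaldehyde in the same medium that oxidises 3.
- **Fallback, from 2 back to 4.** Both hydroxyls are silylated (TBSCl, imidazole, DMF) to the bis-silyl ether F5. The aryl silyl ether alone is cleaved with K2CO3 in MeOH to give phenol F6. F6 is formylated under the same magnesium conditions to salicylaldehyde F7, in which the carbinol oxygen can neither be oxidised nor bind magnesium. Buffered tetrabutylammonium fluoride (AcOH, THF) then returns 4.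

**Step 1.**
- **What may go wrong.** Slow or incomplete hydride transfer to an electron-rich ketone, and acid-promoted ionisation of the para-hydroxybenzylic alcohol in the formic acid medium, with loss of enantiopurity.
- **Fallback, from 1 back to 2.** The phenol is silylated (TBSCl, imidazole) to 4'-(tert-butyldimethylsilyloxy)acetophenone F8. F8 is reduced by Corey–Bakshi–Shibata reduction with the (S)-Me-CBS oxazaborolidine [(S)-1-methyl-3,3-diphenyltetrahydro-1H,3H-pyrrolo[1,2-c][1,3,2]oxazaborole] and BH3·SMe2 to the (R)-carbinol F9. Tetrabutylammonium fluoride then releases 2.

## Further compounds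

F1 | step 5 | (1R)-1-{(2S,3R)-2-[2-(dimethylamino)-2-oxoethyl]-3-hydroxy-2,3-dihydro-1-benzofuran-5-yl}ethyl (2R)-2-methylbutanoate | CN(C)C(=O)C[C@@H]1Oc2ccc([C@@H](C)OC(=O)[C@H](C)CC)cc2[C@H]1O
F2 | step 8 | (1R)-1-{(2R,3S)-3-(3-methylbutanoyloxy)-2-[2-(triethylsilyloxy)ethenyl]-2,3-dihydro-1-benzofuran-5-yl}ethyl (2R)-2-methylbutanoate (E/Z mixture) | CC[Si](CC)(CC)OC=C[C@H]1Oc2ccc([C@@H](C)OC(=O)[C@H](C)CC)cc2[C@@H]1OC(=O)CC(C)C
F3 | step 8 | N,N,N-trimethyl-2-[(2R,3S)-3-(3-methylbutanoyloxy)-5-{(1R)-1-[(2R)-2-methylbutanoyloxy]ethyl}-2,3-dihydro-1-benzofuran-2-yl]-3-oxopropan-1-aminium iodide | C[N+](C)(C)CC(C=O)[C@H]1Oc2ccc([C@@H](C)OC(=O)[C@H](C)CC)cc2[C@@H]1OC(=O)CC(C)C.[I-]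
F4 | step 7 | (1R)-1-[(2R,3S)-2-(2-hydroxyethyl)-3-(3-methylbutanoyloxy)-2,3-dihydro-1-benzofuran-5-yl]ethyl (2R)-2-methylbutanoate | OCC[C@H]1Oc2ccc([C@@H](C)OC(=O)[C@H](C)CC)cc2[C@@H]1OC(=O)CC(C)C
F5 | step 2 | tert-butyl{4-[(1R)-1-(tert-butyldimethylsilyloxy)ethyl]phenoxy}dimethylsilane | C[C@@H](O[Si](C)(C)C(C)(C)C)c1ccc(O[Si](C)(C)C(C)(C)C)cc1
F6 | step 2 | 4-[(1R)-1-(tert-butyldimethylsilyloxy)ethyl]phenol | C[C@@H](O[Si](C)(C)C(C)(C)C)c1ccc(O)cc1
F7 | step 2 | 5-[(1R)-1-(tert-butyldimethylsilyloxy)ethyl]-2-hydroxybenzaldehyde | C[C@@H](O[Si](C)(C)C(C)(C)C)c1ccc(O)c(C=O)c1
F8 | step 1 | 4'-(tert-butyldimethylsilyloxy)acetophenone | CC(=O)c1ccc(O[Si](C)(C)C(C)(C)C)cc1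
F9 | step 1 | (1R)-1-[4-(tert-butyldimethylsilyloxy)phenyl]ethanol | C[C@@H](O)c1ccc(O[Si](C)(C)C(C)(C)C)cc1
A1 | alternative 1 | (1R)-1-(3-formyl-4-hydroxyphenyl)ethyl (2R)-2-methylbutanoate | O=Cc1cc([C@@H](C)OC(=O)[C@H](C)CC)ccc1O
A2 | alternative 1 | (1R)-1-[(2R,3S)-3-hydroxy-2-(prop-1-en-2-yl)-2,3-dihydro-1-benzofuran-5-yl]ethyl (2R)-2-methylbutanoate | C=C(C)[C@H]1Oc2ccc([C@@H](C)OC(=O)[C@H](C)CC)cc2[C@@H]1O
A3 | alternative 2 | (1R)-1-{3-[(1R)-1-(tert-butyldimethylsilyloxy)buta-2,3-dien-1-yl]-4-hydroxyphenyl}ethyl (2R)-2-methylbutanoate | Oc1ccc([C@@H](C)OC(=O)[C@H](C)CC)cc1[C@@H](C=C=C)O[Si](C)(C)C(C)(C)C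
A4 | alternative 2 | (1R)-1-[(2R,3S)-3-(tert-butyldimethylsilyloxy)-2-{3-[methoxy(methyl)amino]-3-oxoprop-1-en-2-yl}-2,3-dihydro-1-benzofuran-5-yl]ethyl (2R)-2-methylbutanoate | C=C(C(=O)N(C)OC)[C@H]1Oc2ccc([C@@H](C)OC(=O)[C@H](C)CC)cc2[C@@H]1O[Si](C)(C)C(C)(C)C
A5 | alternative 3 | (1R)-1-(2,2-dimethyl-2H-chromen-6-yl)ethyl (2R)-2-methylbutanoate | CC1(C)C=Cc2cc([C@@H](C)OC(=O)[C@H](C)CC)ccc2O1
A6 | alternative 3 | (1R)-1-[(3R,4R)-3,4-epoxy-2,2-dimethyl-3,4-dihydro-2H-chromen-6-yl]ethyl (2R)-2-methylbutanoate | CC1(C)Oc2ccc([C@@H](C)OC(=O)[C@H](C)CC)cc2[C@H]3O[C@@H]13
A7 | alternative 3 | (1R)-1-[(3R,4S)-3-hydroxy-2,2-dimethyl-4-(3-methylbutanoyloxy)-3,4-dihydro-2H-chromen-6-yl]ethyl (2R)-2-methylbutanoate | CC1(C)Oc2ccc([C@@H](C)OC(=O)[C@H](C)CC)cc2[C@H](OC(=O)CC(C)C)[C@H]1O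
A8 | alternative 3 | (1R)-1-[(2R,3S)-3-(3-methylbutanoyloxy)-2-(prop-1-en-2-yl)-2,3-dihydro-1-benzofuran-5-yl]ethyl (2R)-2-methylbutanoate | C=C(C)[C@H]1Oc2ccc([C@@H](C)OC(=O)[C@H](C)CC)cc2[C@@H]1OC(=O)CC(C)C
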